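1. Cuts: the phenol ester C–O bond and the side-chain CH2–O(acyl) bond are opened last, the oxirane CH2–O bond is cut in the key step, and the aryl–C(quaternary) bond leads back to an aryl Grignard reagent and 1,3-dichloroacetone.
2. Enabling feature: oxirane C2 is a fully substituted benzylic carbon whose two CH2–O arms (the ring CH2 and the CH2 of the isobutyryloxymethyl group) differ only in what their oxygen is bound to, so C2 maps onto the carbinol carbon of an achiral ArC(OH)(CH2Cl)2.
3. Forward: ortho-iodination and silylation of the phenol; iodine–magnesium exchange and addition to the ketone join the three-carbon unit; the oxirane, the only new ring, is closed enzymatically; isobutyrate then moves the oxirane to the other arm; silyl is finally exchanged for isobutyryl.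
4. Stereochemistry: the single stereocentre is set in step 4 by the enzyme's choice of the pro-S CH2Cl arm (R oxirane); step 5 breaks no bond at that carbon and converts it into the S-configured ester oxirane of the target.

Key step: step 4

Assumption: a halohydrin dehalogenase variant that displaces the chloride of the pro-S arm of 7 can be found by screening an HheC mutant panel; a variant of opposite preference would give the enantiomer by the same steps.

Step 1
Reactants: 1 4-methoxy-3-methylphenol
Product: 2 2-iodo-4-methoxy-5-methylphenol
Conditions: NIS, p-TsOH·H2O (10 mol%), MeCN, 0 °C to rt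
Reagents that add atoms: N-iodosuccinimide, O=C1CCC(=O)N1I
Why: Electrophilic aromatic iodination is steered by the hydroxyl group, whose para position is blocked, and should go to the free ortho position para to the methyl group, not to the ortho position wedged between OH and CH3.

Step 2
Reactants: 2 2-iodo-4-methoxy-5-methylphenol
Product: 3 tert-butyl(2-iodo-4-methoxy-5-methylphenoxy)dimethylsilane
Conditions: TBSCl, imidazole, DMF, rt
Reagents that add atoms: tert-butyldimethylsilyl chloride, CC(C)(C)[Si](C)(C)Cl
Why: Imidazole-promoted O-silylation of a phenol is routine and masks the acidic and nucleophilic oxygen for the organometallic, enzymatic and carboxylate steps while remaining removable by fluoride.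

Step 3
Reactants: 3 tert-butyl(2-iodo-4-methoxy-5-methylphenoxy)dimethylsilane; 4 1,3-dichloroacetone
Product: 7 2-[2-(tert-butyldimethylsilyloxy)-5-methoxy-4-methylphenyl]-1,3-dichloropropan-2-ol, via arylmagnesium chloride 5 (not isolated), via chloromagnesium alkoxide 6 (not isolated)
Conditions: iPrMgCl·LiCl, THF, −20 °C; then cannulated into 4, THF, −78 °C; AcOH quench at −78 °C
Reagents that add atoms: none
Why: Iodine–magnesium exchange with the turbo-Grignard reagent is fast on the aryl iodide at low temperature, the covalent arylmagnesium species should not undergo oxygen-to-carbon silyl shift, and its 1,2-addition to the ketone followed by a cold acidic quench is the established way from aryl Grignard reagents and 1,3-dichloroacetone to 2-aryl-1,3-dichloropropan-2-ols with both C–Cl bonds kept.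

Step 4
Reactants: 7 2-[2-(tert-butyldimethylsilyloxy)-5-methoxy-4-methylphenyl]-1,3-dichloropropan-2-ol
Product: 8 (R)-2-[2-(tert-butyldimethylsilyloxy)-5-methoxy-4-methylphenyl]-2-(chloromethyl)oxirane
Conditions: halohydrin dehalogenase HheC variant (selected from a mutant panel), Tris-SO4 buffer pH 7.5, DMSO (10% v/v), 25 °C, pH-stat with aq. NaOH; MTBE extraction
Reagents that add atoms: none
Why: Proposed new method: the tertiary hydroxyl of achiral 7 is hydrogen-bonded to the catalytic serine and deprotonated by the tyrosinate of the Ser-Tyr-Arg triad while one CH2Cl arm sits in the halide-binding site anti-periplanar to the oxygen, so the oxygen displaces that chloride in an intramolecular SN2 reaction. The closest known reaction type is the halohydrin dehalogenase closure of 1,3-dichloropropan-2-ol to epichlorohydrin, together with the reversible closure of tertiary halohydrins to 2,2-disubstituted oxiranes by the same enzyme class; a 2-aryl carbinol with an ortho silyloxy group has not been shown. The oxirane closes in the 3-exo-tet mode. The new stereocentre is under catalyst control: the aryl group is held in the hydrophobic pocket and only the pro-S arm reaches the halide site, which gives the R oxirane. The step needs selection between two enantiotopic arms without later erosion; 7 has a single hydroxyl and can close only once, the silyl ether keeps the phenol from competing as a nucleophile, and chloride-free buffer with early extraction limits re-opening by chloride and the slow uncatalysed closure.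

Step 5
Reactants: 8 (R)-2-[2-(tert-butyldimethylsilyloxy)-5-methoxy-4-methylphenyl]-2-(chloromethyl)oxirane; 9 isobutyric acid
Product: 12 (S)-{2-[2-(tert-butyldimethylsilyloxy)-5-methoxy-4-methylphenyl]oxiran-2-yl}methyl 2-methylpropanoate, via caesium isobutyrate 10 (not isolated), via caesium chlorohydrin alkoxide 11 (not isolated)
Conditions: 9 (1.5 equiv), Cs2CO3 (0.75 equiv), MeOH, rt, then concentrated and dried in vacuo; 8, DMF, 4 Å MS, 60 °C
Reagents that add atoms: none
Why: Caesium isobutyrate should open the 2,2-disubstituted oxirane by SN2 attack at its unsubstituted CH2, and the β-chloro alkoxide 11 then closes 3-exo-tet onto the chloromethyl carbon (Williamson-type closure, the pathway by which carboxylates turn epichlorohydrins into glycidyl esters), so no bond at the stereocentre is broken and the descriptor changes from R to S only because the oxirane now sits on the other arm.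

Step 6
Reactants: 12 (S)-{2-[2-(tert-butyldimethylsilyloxy)-5-methoxy-4-methylphenyl]oxiran-2-yl}methyl 2-methylpropanoate
Product: 14 (S)-{2-[2-(isobutyryloxy)-5-methoxy-4-methylphenyl]oxiran-2-yl}methyl 2-methylpropanoate, via tetrabutylammonium phenoxide 13 (not isolated)
Conditions: (iPrCO)2O (3 equiv), Bu4NF (1.2 equiv, slow addition), THF, −40 to 0 °C
Reagents that add atoms: isobutyric anhydride, CC(C)C(=O)OC(=O)C(C)C
Why: Fluoride cleaves the aryl silyl ether, and the phenoxide is O-acylated by the anhydride already present before it can attack the oxirane or the side-chain ester (one-pot silyl ether to ester exchange), leaving the stereocentre untouched.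

Compound list
1 | 4-methoxy-3-methylphenol | COc1ccc(O)cc1C | starting material
2 | 2-iodo-4-methoxy-5-methylphenol | COc1cc(I)c(O)cc1C | intermediate
3 | tert-butyl(2-iodo-4-methoxy-5-methylphenoxy)dimethylsilane | COc1cc(I)c(O[Si](C)(C)C(C)(C)C)cc1C | intermediate
4 | 1,3-dichloroacetone (1,3-dichloropropan-2-one) | ClCC(=O)CCl | starting material
5 | [2-(tert-butyldimethylsilyloxy)-5-methoxy-4-methylphenyl]magnesium chloride (not isolated) | COc1cc([Mg]Cl)c(O[Si](C)(C)C(C)(C)C)cc1C | intermediate
6 | chloromagnesium 2-[2-(tert-butyldimethylsilyloxy)-5-methoxy-4-methylphenyl]-1,3-dichloropropan-2-olate (not isolated) | COc1cc(C(O[Mg]Cl)(CCl)CCl)c(O[Si](C)(C)C(C)(C)C)cc1C | intermediate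
7 | 2-[2-(tert-butyldimethylsilyloxy)-5-methoxy-4-methylphenyl]-1,3-dichloropropan-2-ol (achiral) | COc1cc(C(O)(CCl)CCl)c(O[Si](C)(C)C(C)(C)C)cc1C | intermediate
8 | (R)-2-[2-(tert-butyldimethylsilyloxy)-5-methoxy-4-methylphenyl]-2-(chloromethyl)oxirane | COc1cc([C@]2(CCl)CO2)c(O[Si](C)(C)C(C)(C)C)cc1C | intermediate
9 | isobutyric acid (2-methylpropanoic acid) | CC(C)C(=O)O | starting material
10 | caesium isobutyrate (not isolated) | CC(C)C(=O)[O-].[Cs+] | intermediate
11 | caesium (R)-2-[2-(tert-butyldimethylsilyloxy)-5-methoxy-4-methylphenyl]-1-chloro-3-(isobutyryloxy)propan-2-olate (not isolated) | COc1cc([C@]([O-])(CCl)COC(=O)C(C)C)c(O[Si](C)(C)C(C)(C)C)cc1C.[Cs+] | intermediate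
12 | (S)-{2-[2-(tert-butyldimethylsilyloxy)-5-methoxy-4-methylphenyl]oxiran-2-yl}methyl 2-methylpropanoate | COc1cc([C@@]2(COC(=O)C(C)C)CO2)c(O[Si](C)(C)C(C)(C)C)cc1C | intermediate
13 | tetrabutylammonium 2-[(S)-2-(isobutyryloxymethyl)oxiran-2-yl]-4-methoxy-5-methylphenoxide (not isolated) | COc1cc([C@@]2(COC(=O)C(C)C)CO2)c([O-])cc1C.CCCC[N+](CCCC)(CCCC)CCCC | intermediate
14 | (S)-{2-[2-(isobutyryloxy)-5-methoxy-4-methylphenyl]oxiran-2-yl}methyl 2-methylpropanoate | COc1cc([C@@]2(COC(=O)C(C)C)CO2)c(OC(=O)C(C)C)cc1C | target

Total step count: 6. Longest linear sequence: 6 steps (1 to 14).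

Steps most likely to fail

Step 4. The ortho-silyloxy aryl carbinol may bind poorly in the enzyme pocket, and the two enantiotopic arms may be discriminated insufficiently. Enantiomeric purity may also erode through chloride re-opening of the product or through uncatalysed closure. The fallback sets out from 3 and returns at 12, using known chemistry only. Iodine–magnesium exchange of 3 (iPrMgCl·LiCl, via 5) and CuI-catalysed carbomagnesiation of the chloromagnesium alkoxide of propargyl alcohol should give 2-[2-(tert-butyldimethylsilyloxy)-5-methoxy-4-methylphenyl]prop-2-en-1-ol F1. Sharpless asymmetric epoxidation (Ti(OiPr)4, D-(−)-diethyl tartrate, tBuOOH, 4 Å MS, CH2Cl2, −20 °C) should then give (R)-{2-[2-(tert-butyldimethylsilyloxy)-5-methoxy-4-methylphenyl]oxiran-2-yl}methanol F2. Acylation of F2 with isobutyric anhydride, Et3N and catalytic DMAP gives 12, which continues with step 6.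

Step 5. Direct displacement at the chloromethyl carbon would deliver the enantiomer. Liberated chloride can re-open unreacted 8 to a symmetric dichloro alkoxide and racemise it. The transient alkoxide may also pull the silyl group from the neighbouring phenol oxygen, or moist carboxylate may cleave the aryl silyl ether. The fallback sets out from 8 and returns at 12 by separating opening and closure. Opening with excess isobutyric acid 9 buffered by a substoichiometric amount of its caesium salt 10 (DMF, 50 °C) protonates the alkoxide as it forms and should give (R)-2-[2-(tert-butyldimethylsilyloxy)-5-methoxy-4-methylphenyl]-3-chloro-2-hydroxypropyl 2-methylpropanoate F3. After isolation, F3 is closed cold with NaH in THF (−20 to 0 °C) to give 12.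

Step 6. The liberated phenoxide may attack the oxirane CH2 or the side-chain ester intramolecularly before it is acylated, and basic fluoride may open the oxirane. The fallback sets out from 12 and returns at 14 by avoiding the free phenoxide. Desilylation with Bu4NF buffered by an equimolar amount of acetic acid (THF, 0 °C) should give the neutral phenol (S)-[2-(2-hydroxy-5-methoxy-4-methylphenyl)oxiran-2-yl]methyl 2-methylpropanoate F4. F4 is then acylated in a separate operation with isobutyryl chloride, pyridine and catalytic DMAP (CH2Cl2, −20 °C) to give 14.

Further compounds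
F1 | step 4 | 2-[2-(tert-butyldimethylsilyloxy)-5-methoxy-4-methylphenyl]prop-2-en-1-ol | COc1cc(C(=C)CO)c(O[Si](C)(C)C(C)(C)C)cc1C
F2 | step 4 | (R)-{2-[2-(tert-butyldimethylsilyloxy)-5-methoxy-4-methylphenyl]oxiran-2-yl}methanol | COc1cc([C@@]2(CO)CO2)c(O[Si](C)(C)C(C)(C)C)cc1C
F3 | step 5 | (R)-2-[2-(tert-butyldimethylsilyloxy)-5-methoxy-4-methylphenyl]-3-chloro-2-hydroxypropyl 2-methylpropanoate | COc1cc([C@](O)(CCl)COC(=O)C(C)C)c(O[Si](C)(C)C(C)(C)C)cc1C
F4 | step 6 | (S)-[2-(2-hydroxy-5-methoxy-4-methylphenyl)oxiran-2-yl]methyl 2-methylpropanoate | COc1cc([C@@]2(COC(=O)C(C)C)CO2)c(O)cc1C
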